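**Assumptions (one line each):**
- The removable chiral ester auxiliary 8-phenylmenthol is treated as a reagent, like a protecting group.
- The enantiomer of the auxiliary that favours the (1S,2R) core is used; the sense of induction is to be established from which diastereomer predominates.

**Target check:** the SMILES is a 1-aryl-1,2-dihydronaphthalene with a guaiacyl group at C1 and CH2OH groups at C2 and C3. The C3=C4 alkene is fused to a 7-hydroxy-6-methoxy arene. The configuration is (1S,2R), which puts the C1 aryl and the C2 CH2OH trans.

## Retrosynthetic overview
1. The target diol comes from a diester by DIBAL-H reduction, which also releases the chiral alcohol.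
2. The dihydronaphthalene ring is built in one operation by oxidative dimerisation of a chiral ferulate ester. The key bond is C8–C8′ (C2–C3 of the product), formed by radical–radical coupling of two phenoxyl radicals. The C1–C8a bond then closes by quinone-methide/aryl cyclisation, and the trans stereochemistry is relayed from C2.
3. The ferulate ester comes from para-hydroarylation of guaiacol with a chiral propiolate, and guaiacol comes from mono-O-methylation of catechol.
4. Only one ring is formed, in the coupling step; both arenes are already present.

## Route

**Step 1**
Reactants: 1 (catechol)
Product: 2 (guaiacol, 2-methoxyphenol)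
Conditions: Me2SO4 (1 equiv), NaOH (1 equiv), H2O, 0 → 60 °C
Reagents that add atoms: dimethyl sulfate, COS(=O)(=O)OC
Why: Williamson mono-O-methylation of the mono-phenoxide (the standard catechol → guaiacol process), with veratrole and unreacted catechol removed by distillation or extraction.

**Step 2**
Reactants: 3 (propiolic acid)
Product: 4 (8-phenylmenthyl propiolate)
Conditions: 8-phenylmenthol (1.0 equiv, the enantiomer that gives 6 in step 4), EDC·HCl, DMAP (cat.), CH2Cl2, 0 °C → rt
Reagents that add atoms: 8-phenylmenthol, CC1CCC(C(C1)O)C(C)(C)c1ccccc1
Why: carbodiimide (Steglich) esterification attaches the removable chiral auxiliary, which will bias the facial selectivity of the later radical coupling.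

**Step 3**
Reactants: 2 (guaiacol, 3 equiv) and 4
Product: 5 (8-phenylmenthyl (E)-ferulate)
Conditions: Pd(OAc)2 (5 mol%), TFA/CH2Cl2 (1:1), 25 °C; then PhSSPh (5 mol%), 450 nm light, 2 h
Reagents that add atoms: none
Why: Fujiwara-type Pd(II) hydroarylation of the propiolate goes para to the more activating OH of guaiacol, giving a (Z)-cinnamate. Thiyl-radical catalysed isomerisation then converts it to the E isomer, which is conjugated and thermodynamically favoured.

**Step 4**
Reactants: 5 (two equivalents)
Product: 6 (diester of the (1S,2R) 1-aryl-1,2-dihydronaphthalene-2,3-dicarboxylic acid with 8-phenylmenthol, both esters chiral)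
Conditions: Ag2O (1.5 equiv), acetone/CH2Cl2 1:1 (0.2 M), 25 °C, dark, 24 h; then silica gel chromatography/HPLC to isolate the (1S,2R) diastereomer
Reagents that add atoms: none (Ag2O is only the one-electron oxidant)
Why: Proposed new method: Ag(I) oxidises each phenol to a phenoxyl radical with spin density at C8, and C8–C8′ radical coupling gives a bis-quinone methide. The bulky phenylmenthyl esters are meant to bias which face of C8 couples. One quinone methide then tautomerises to the phenol/cinnamate, and its ring carbon para to OMe attacks C7 of the other quinone methide, anti to the C8 ester, closing the ring with C1/C2 trans. The closest known reactions are the Ag2O dehydrodimerisation of methyl ferulate and the sinapate → aryldihydronaphthalene lignan coupling; using a chiral ester auxiliary to control the absolute configuration is the new element.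

**Step 5**
Reactants: 6
Product: 7 (target, (1S,2R)-1-(4-hydroxy-3-methoxyphenyl)-2,3-bis(hydroxymethyl)-6-methoxy-1,2-dihydronaphthalen-7-ol)
Conditions: DIBAL-H (12 equiv), toluene/CH2Cl2, −78 → 0 °C; then aqueous Rochelle salt
Reagents that add atoms: none (hydride only)
Why: DIBAL-H reduces both esters 1,2 to the allylic and aliphatic primary alcohols and releases 8-phenylmenthol for recovery. The conditions are non-basic, so C1 and C2 are not epimerised, and the free phenols are tolerated as aluminium phenoxides.

## Self-check
- **Atom balance in step 4:** 2 × 5 − 2 H = 6. One vinyl H at C8′ and the aryl H at C6′ are lost, and the C7–H, C8–H, C7′–H and both phenol OH groups are retained.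
- **Ring pattern:** ring closure at C6′, para to OMe, gives the 7-OH/6-OMe arene. The C1 aryl is guaiacyl, and C3=C4 remains conjugated, as in the target.
- **Stereocentres:** C2 is set in the radical coupling and C1 is set by the anti cyclisation. Neither is touched again in step 5.
- **Step 5:** the product is C20H22O6, and the SMILES of 6 and 7 carry the same core chirality marks.

## Compound list
| No. | Name | SMILES | Role |
|---|---|---|---|
| 1 | Catechol | Oc1ccccc1O | starting material |
| 2 | Guaiacol | COc1ccccc1O | intermediate |
| 3 | Propiolic acid | C#CC(=O)O | starting material |
| 4 | 8-Phenylmenthyl propiolate (hand of the auxiliary not drawn in 4–6 or in step 2) | C#CC(=O)OC1CC(C)CCC1C(C)(C)c1ccccc1 | intermediate |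
| 5 | 8-Phenylmenthyl (E)-ferulate | COc1cc(/C=C/C(=O)OC2CC(C)CCC2C(C)(C)c2ccccc2)ccc1O | intermediate |
| 6 | (1S,2R)-Dihydronaphthalene-2,3-dicarboxylate bis(8-phenylmenthyl) ester | COc1cc([C@H]2c3cc(O)c(OC)cc3C=C(C(=O)OC4CC(C)CCC4C(C)(C)c4ccccc4)[C@@H]2C(=O)OC4CC(C)CCC4C(C)(C)c4ccccc4)ccc1O | intermediate |
| 7 | Target, CID10473569 | COc1cc([C@H]2c3cc(O)c(OC)cc3C=C(CO)[C@@H]2CO)ccc1O | target |

**Total steps:** 5. **Longest linear sequence:** 4 steps (1 → 2 → 5 → 6 → 7; the branch 3 → 4 is also 4 steps to the target).

## Three steps most likely to fail
1. **Step 4 (coupling).** The 8–8′ cyclised product competes with 8–5′ and 8–O–4′ dimers and with over-oxidation to the naphthalene, and the diastereoselectivity from the remote ester auxiliary may be low.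
   - Fallback: make the bis-ferulate of threo-butane-2,3-diol, in the antipode that leads to the (1S,2R) core, so that the 8–8′ coupling is intramolecular and the C2-symmetric tether controls the configuration. Alternatively, couple the achiral dimethyl ester and resolve it by preparative chiral HPLC.
2. **Step 3 (hydroarylation).** Regioselectivity (C4 vs C5 of guaiacol), catalyst poisoning by the phenol, and an incomplete Z→E isomerisation could each cause failure.
   - Fallback: para-iodinate guaiacol with NIS, then run a Mizoroki–Heck reaction with 8-phenylmenthyl acrylate, which gives the E-cinnamate directly.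
3. **Step 5 (reduction).** Conjugate (1,4) reduction of the hindered trisubstituted enoate, or incomplete cleavage of the bulky esters, could occur.
   - Fallback: transesterify to the dimethyl diester with Ti(OiPr)4/MeOH, which releases the auxiliary. Then protect the phenols as acetates and reduce with LiAlH4 at −20 °C, or reduce with LiBH4, before removing the acetates.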